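| flask | left-handed substrate | right-handed substrate | solid reagent | remark | time |
|---|---|---|---|---|---|
| north-west | 0.050 M | 0.050 M | 0.40 M | run made earlier |  |
| flask | 0.10 M | 0.10 M | 0.400 M |  | 8.0 h |
north-west run (percent of the left-handed substrate and right-handed substrate together charged)

| time / min | left-handed product / % |
|---|---|
| 4.00 | 0.8 |
| 8.00 | 2.2 |
| 15.0 | 5.3 |
| 25.0 | 10.8 |
| 50.0 | 22.8 |

(each reading ± 0.5 percentage points)
- coupling partner is single-handed; left-handed substrate and right-handed substrate are mirror images of each other, charged as a racemate, each of them at the stated concentration
- given per volume of solution although it is solid: solid reagent
- the numbers in the tables scatter with a standard deviation of 0.5 percentage points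
- reactions considered so far: coupling partner + left-handed substrate -> left-handed product; coupling partner + right-handed substrate -> right-handed product; left-handed substrate <-> achiral form; right-handed substrate <-> achiral form; solid reagent <-> coupling partner
- at the start none of the solid reagent is in solution
- the handed part of coupling partner does not stay in what it makes, so the products of the two hands are mirror images too
- how much left-handed product there is at 8.0 h, in percent of the left-handed substrate and right-handed substrate together charged
- concentration of coupling partner in solution at 8.0 h, in percent of saturation

1. The constants of the flask are hidden, so a pace has to come from the north-west run. That run holds the same solid reagent, but the flask has twice its charge of each substrate.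

2. In the north-west run, after a lag, left-handed product climbs by 5.50 × 10⁻⁴ M min⁻¹ and then by 4.80 × 10⁻⁴ M min⁻¹, although left-handed substrate is being used. This reckoning therefore reads the pace as set by the dissolving solid reagent and carries it to the flask.

3. The delivery time is the charge of left-handed substrate divided by that pace: 3.47 h for the flask and 1.74 h for the north-west run. The north-west run stops at 50.0 min, well inside its delivery time, so it ends mid-climb at 22.8%. The flask runs past its delivery time, so it should end at its end state.

4. In the flask, solid reagent exceeds the substrates together, which makes substrate the limiting reagent. About 0.200 M of solid reagent stays, solid or dissolved, so coupling partner can rise close to saturation. Equal charges put left-handed product near 50.0%, and a little above it if coupling partner prefers that hand and the achiral form passes right-handed substrate over to the left hand. This reckoning commits to left-handed product a little above that figure and to coupling partner close to saturation.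

5. The forecast, higher on product than this reckoning, gives 80% and 90%: “the partner is no longer consumed and climbs towards saturation”.

The flask gives 53.7% and 98.2%.

    coupling partner + left-handed substrate → left-handed product (k = 1.52 M⁻¹ min⁻¹)
    coupling partner + right-handed substrate → right-handed product (k = 0.946 M⁻¹ min⁻¹)
    left-handed substrate ⇌ achiral form (K = 1.61, k = 0.0121 min⁻¹)
    right-handed substrate ⇌ achiral form (K = 1.61, k = 0.0121 min⁻¹)
    solid reagent ⇌ coupling partner, rate k5*(cs5 - [coupling partner]) while solid is left; crystals form when [coupling partner] > cs5 (solubility = 49.0 mM, k = 0.0301 min⁻¹)

At 8.00 h, past its delivery time of 3.47 h, the flask keeps 0.11% of its left-handed substrate and 0.17% of its right-handed substrate, and right-handed product stands at 45.6%. The neighbouring flask has the same charges but is read at 3.0 h, short of the delivery time. The carried pace gives it 43.2% of left-handed product. That neighbouring flask holds 43.1%, with 5.6% of its left-handed substrate still there.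

All runs are simulated for substances that don't exist; the scatter is artificial.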